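**Plan** (labdane numbering: ring A = C1–C5 + C10, ring B = C5–C10, C17 = carboxyl carbon on C8, C11–C15 = side chain, C20 = methyl on C10)
- Cuts, in order: C8–C17 (C7=C8 enol triflate + CO), then C9–C11 (C8=C9 enol triflate + C11–C15 zinc reagent), which leaves a trans-decalone with the carbonyl on C9; its ring A is then cut at C1–C10 and C2–C3.
- Enabling feature: in ring A, C1 and C2 are two adjacent unsubstituted CH2 groups held between the quaternary C10 (α to a temporary C9 carbonyl, so it can be an enolate carbon) and C3 (on the gem-dimethyl carbon C4, so it can be a non-enolisable aldehyde). A vinylphosphonium salt delivers C1–C2, first as acceptor, then as ylide.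
- Forward: ring B is 2-methylcyclohex-2-enone; the C3–C4 unit is added at C5 by asymmetric Mukaiyama–Michael reaction; ring A is closed in the key step; C2=C3 is hydrogenated; the C9 carbonyl is exchanged for the side chain and moved to C8 by hydroboration–oxidation; C8 is carbonylated.
- Stereochemistry: C5 from the catalyst (step 1); C10 from C5 (key step, trans); C9 from C10 (hydroboration on the α face); C13 from methyl hydrogen (R)-3-methylglutarate.

Key step: step 2

Assumption: the oxazaborolidinium catalyst is taken to discriminate the faces of the α-methyl enone in the same sense as for cyclohex-2-enone; both catalyst antipodes are available, and the one that gives the (1R) adduct 3 is used.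

**Step 1**
Reactants: 1 2-methylcyclohex-2-en-1-one; 2 2-methyl-1-(trimethylsilyloxy)prop-1-ene
Product: 3 2-methyl-2-[(1R)-2-methyl-3-(trimethylsilyloxy)cyclohex-2-en-1-yl]propanal
Conditions: o-tolyl-CBS-oxazaborolidine·HNTf2 (10 mol%, antipode as stated in the assumption), Ph3PO (15 mol%), toluene, −40 to −20 °C; Et3N quench, non-aqueous work-up
Reagents that add atoms: none
Why: Proposed new method: the chiral oxazaborolidinium ion binds the enone carbonyl and shields one face of the β-carbon C5, the enol silane 2 attacks the open face (C4–C5 bond, C5 set by the catalyst), and the Me3Si group of the resulting silyloxocarbenium ion is relayed by Ph3PO to the boron-bound enolate oxygen, which releases the catalyst and leaves the enol silane with its double bond fixed between C9 and C10; the closest known reaction type is the oxazaborolidinium-catalysed enantioselective Mukaiyama–Michael addition of silyl ketene acetals to cyclic enones, extended here to a less nucleophilic aldehyde-derived enol silane and an α-methyl enone.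

**Step 2**
Reactants: 3 2-methyl-2-[(1R)-2-methyl-3-(trimethylsilyloxy)cyclohex-2-en-1-yl]propanal; 4 ethenyl(triphenyl)phosphonium bromide
Product: 7 (4aS,8aS)-5,5,8a-trimethyl-3,4,4a,5,8,8a-hexahydronaphthalen-1(2H)-one, via ammonium enolate 5 (not isolated), via phosphonium ylide 6 (not isolated)
Conditions: 3 added slowly to 4 (1.5 equiv) and Bu4N[Ph3SiF2] (1.1 equiv), MeCN–THF, 0 °C; then 60 °C
Reagents that add atoms: none
Why: Fluoride removes the silyl group from 3 and frees the tetrasubstituted enolate 5, whose carbon C10 adds to the vinylphosphonium salt 4 (new C1–C10 bond) to give the ylide 6; the ylide carbon C2 then attacks the aldehyde C3 and, through the oxaphosphetane, gives the C2=C3 double bond (new C2–C3 bond) with loss of Ph3PO. The closest known reaction type is the Schweizer annulation, conjugate addition of an enolate to a vinylphosphonium salt followed by intramolecular Wittig olefination, which is established for cyclopentenes and cyclohexenes. Ring A is closed as a six-membered ring in the Wittig step (6-exo attack of the ylide carbon on the aldehyde carbonyl), so that the four-carbon unit C3–C4–C5–C10 and the two-carbon unit C1–C2 are joined in a (4+2) sense. The quaternary stereocenter C10 is controlled by C5: allylic 1,2-strain with the C10 methyl group holds the bulky C5 substituent pseudoaxial, the salt enters on the opposite face, and C1 ends trans to C4, which gives the trans ring fusion with the methyl group on the β face. The step needs alkylation at C10 and not at C8, and Michael addition and not aldol addition; the first is secured by the regiodefined enol silane and the absence of a proton source, the second by the non-enolisable neopentyl aldehyde, by the strained four-membered ring that an intramolecular aldol would require, and by keeping 4 in excess through slow addition of 3.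

**Step 3**
Reactants: 7 (4aS,8aS)-5,5,8a-trimethyl-3,4,4a,5,8,8a-hexahydronaphthalen-1(2H)-one
Product: 8 (4aS,8aS)-5,5,8a-trimethyloctahydronaphthalen-1(2H)-one
Conditions: H2 (1 atm), Pd/C, EtOAc, rt
Reagents that add atoms: none
Why: Heterogeneous hydrogenation of the cis-disubstituted C2=C3 alkene should proceed without touching the ketone or either stereocenter.

**Step 4**
Reactants: 8 (4aS,8aS)-5,5,8a-trimethyloctahydronaphthalen-1(2H)-one
Product: 10 (4aS,8aS)-5,5,8a-trimethyl-3,4,4a,5,6,7,8,8a-octahydronaphthalen-1-yl trifluoromethanesulfonate, via potassium enolate 9 (not isolated)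
Conditions: KN(SiMe3)2, THF, −78 °C; PhNTf2, −78 to 0 °C
Reagents that add atoms: N-phenylbis(trifluoromethanesulfonimide), O=S(=O)(N(c1ccccc1)S(=O)(=O)C(F)(F)F)C(F)(F)F
Why: Enol triflate formation is regiochemically unambiguous because the ketone has α-hydrogens only on C8 (C10 is quaternary), so a single C8=C9 triflate should form.

**Step 5**
Reactants: 11 (3R)-5-methoxy-3-methyl-5-oxopentanoic acid
Product: 12 methyl (3R)-5-hydroxy-3-methylpentanoate
Conditions: BH3·THF (1.05 equiv), THF, −15 to 0 °C; MeOH quench, aqueous work-up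
Reagents that add atoms: none
Why: Borane reduces a carboxylic acid much faster than an ester, so only the acid terminus should be reduced, and the stereocenter is not involved.

**Step 6**
Reactants: 12 methyl (3R)-5-hydroxy-3-methylpentanoate
Product: 13 methyl (3R)-5-{[tert-butyl(dimethyl)silyl]oxy}-3-methylpentanoate
Conditions: TBSCl, imidazole, CH2Cl2, 0 °C to rt (crude 12 used at once)
Reagents that add atoms: tert-butyldimethylsilyl chloride, CC(C)(C)[Si](C)(C)Cl
Why: Silyl ether formation on the primary alcohol is routine and, done immediately, should forestall lactonisation of the δ-hydroxy ester.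

**Step 7**
Reactants: 13 methyl (3R)-5-{[tert-butyl(dimethyl)silyl]oxy}-3-methylpentanoate
Product: 14 (3S)-5-{[tert-butyl(dimethyl)silyl]oxy}-3-methylpentan-1-ol
Conditions: LiAlH4, Et2O, 0 °C
Reagents that add atoms: none
Why: Hydride reduction of the ester to the primary alcohol should leave the silyl ether intact at 0 °C (the descriptor changes only through the priority rules).

**Step 8**
Reactants: 14 (3S)-5-{[tert-butyl(dimethyl)silyl]oxy}-3-methylpentan-1-ol
Product: 15 tert-butyl{[(3R)-5-iodo-3-methylpentyl]oxy}dimethylsilane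
Conditions: I2, PPh3, imidazole, CH2Cl2, 0 °C to rt
Reagents that add atoms: iodine, [I][I]
Why: Appel-type iodination of an unhindered primary alcohol by SN2 displacement of the alkoxyphosphonium ion; the remote stereocenter is untouched.

**Step 9**
Reactants: 10 (4aS,8aS)-5,5,8a-trimethyl-3,4,4a,5,6,7,8,8a-octahydronaphthalen-1-yl trifluoromethanesulfonate; 15 tert-butyl{[(3R)-5-iodo-3-methylpentyl]oxy}dimethylsilane
Product: 17 tert-butyldimethyl{[(3S)-3-methyl-5-[(4aS,8aS)-5,5,8a-trimethyl-3,4,4a,5,6,7,8,8a-octahydronaphthalen-1-yl]pentyl]oxy}silane, via alkylzinc iodide 16 (not isolated)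
Conditions: 15, Zn dust, LiCl, THF, 40 °C; then 10, PdCl2(dppf) (5 mol%), THF–NMP, 50 °C
Reagents that add atoms: none
Why: Negishi sp2–sp3 cross-coupling, in which oxidative addition of the alkenyl triflate to zerovalent palladium, transmetalation from the primary alkylzinc iodide (made by LiCl-assisted zinc insertion, which tolerates the silyl ether) and reductive elimination should form the C9–C11 bond without affecting C13.

**Step 10**
Reactants: 17 tert-butyldimethyl{[(3S)-3-methyl-5-[(4aS,8aS)-5,5,8a-trimethyl-3,4,4a,5,6,7,8,8a-octahydronaphthalen-1-yl]pentyl]oxy}silane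
Product: 19 (1R,2R,4aS,8aS)-1-[(3S)-5-{[tert-butyl(dimethyl)silyl]oxy}-3-methylpentyl]-5,5,8a-trimethyldecahydronaphthalen-2-ol, via C8 alkylborane 18 (not isolated)
Conditions: BH3·THF, THF, 0 °C to rt; then NaOH, H2O2, 0 °C to rt
Reagents that add atoms: hydrogen peroxide, OO
Why: Hydroboration–oxidation, in which borane adds syn to the trisubstituted C8=C9 alkene from the α face (opposite the axial C10 methyl group) with boron on the less substituted C8, should set C9 with hydrogen α and the side chain β, and the oxidation proceeds with retention.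

**Step 11**
Reactants: 19 (1R,2R,4aS,8aS)-1-[(3S)-5-{[tert-butyl(dimethyl)silyl]oxy}-3-methylpentyl]-5,5,8a-trimethyldecahydronaphthalen-2-ol
Product: 20 (1R,4aS,8aS)-1-[(3S)-5-{[tert-butyl(dimethyl)silyl]oxy}-3-methylpentyl]-5,5,8a-trimethyloctahydronaphthalen-2(1H)-one
Conditions: Dess–Martin periodinane, CH2Cl2, rt
Reagents that add atoms: none
Why: Dess–Martin oxidation of the secondary alcohol under near-neutral conditions should keep C9, whose configuration (side chain equatorial) is in any case the thermodynamically preferred one.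

**Step 12**
Reactants: 20 (1R,4aS,8aS)-1-[(3S)-5-{[tert-butyl(dimethyl)silyl]oxy}-3-methylpentyl]-5,5,8a-trimethyloctahydronaphthalen-2(1H)-one
Product: 22 (1R,4aS,8aS)-1-[(3S)-5-{[tert-butyl(dimethyl)silyl]oxy}-3-methylpentyl]-5,5,8a-trimethyl-1,4,4a,5,6,7,8,8a-octahydronaphthalen-2-yl trifluoromethanesulfonate, via potassium enolate 21 (not isolated)
Conditions: KN(SiMe3)2, THF, −78 °C; PhNTf2, −78 to 0 °C
Reagents that add atoms: N-phenylbis(trifluoromethanesulfonimide), O=S(=O)(N(c1ccccc1)S(=O)(=O)C(F)(F)F)C(F)(F)F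
Why: Kinetic deprotonation by the bulky amide should occur at the accessible C7 methylene and not at the hindered tertiary C9 next to the quaternary C10, and O-sulfonylation of that enolate fixes the double bond at C7=C8.

**Step 13**
Reactants: 22 (1R,4aS,8aS)-1-[(3S)-5-{[tert-butyl(dimethyl)silyl]oxy}-3-methylpentyl]-5,5,8a-trimethyl-1,4,4a,5,6,7,8,8a-octahydronaphthalen-2-yl trifluoromethanesulfonate
Product: 24 (3S)-3-methyl-5-[(1R,4aS,8aS)-5,5,8a-trimethyl-2-{[(trifluoromethyl)sulfonyl]oxy}-1,4,4a,5,6,7,8,8a-octahydronaphthalen-1-yl]pentyl acetate, via primary alcohol 23 (not isolated)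
Conditions: HF·pyridine, THF–pyridine, 0 °C to rt; then excess Ac2O, DMAP, rt (one pot)
Reagents that add atoms: acetic anhydride, CC(=O)OC(C)=O
Why: Fluoride cleavage of the primary silyl ether followed by DMAP-catalysed acetylation in the same flask should leave the enol triflate, which is inert to both reagents, untouched.

**Step 14**
Reactants: 24 (3S)-3-methyl-5-[(1R,4aS,8aS)-5,5,8a-trimethyl-2-{[(trifluoromethyl)sulfonyl]oxy}-1,4,4a,5,6,7,8,8a-octahydronaphthalen-1-yl]pentyl acetate
Product: 25 (1R,4aS,8aS)-1-[(3S)-5-(acetyloxy)-3-methylpentyl]-5,5,8a-trimethyl-1,4,4a,5,6,7,8,8a-octahydronaphthalene-2-carboxylic acid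
Conditions: Pd(OAc)2 (5 mol%), dppf (10 mol%), CO (1 atm), KOAc, DMF–H2O, 60 °C; dilute HCl work-up
Reagents that add atoms: carbon monoxide, [C-]#[O+]; water, O
Why: Palladium-catalysed hydroxycarbonylation of the alkenyl triflate (oxidative addition, CO insertion, capture of the acylpalladium species by water) should give the conjugated acid with the double bond fixed at C7=C8, and the mild acetate base should spare the primary acetate.

**Compound list**
1 | 2-methylcyclohex-2-en-1-one | CC1=CCCCC1=O | starting material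
2 | 2-methyl-1-(trimethylsilyloxy)prop-1-ene | CC(C)=CO[Si](C)(C)C | starting material
3 | 2-methyl-2-[(1R)-2-methyl-3-(trimethylsilyloxy)cyclohex-2-en-1-yl]propanal | C[Si](C)(C)OC1=C(C)[C@H](C(C)(C)C=O)CCC1 | intermediate
4 | ethenyl(triphenyl)phosphonium bromide | C=C[P+](c1ccccc1)(c1ccccc1)c1ccccc1.[Br-] | starting material
5 | tetrabutylammonium (3R)-2-methyl-3-(2-methyl-1-oxopropan-2-yl)cyclohex-1-en-1-olate (not isolated) | [O-]C1=C(C)[C@H](C(C)(C)C=O)CCC1.CCCC[N+](CCCC)(CCCC)CCCC | intermediate
6 | 2-methyl-2-[(1S,2S)-2-methyl-3-oxo-2-[2-(triphenylphosphoranylidene)ethyl]cyclohexyl]propanal (not isolated) | O=C1CCC[C@@H](C(C)(C)C=O)[C@]1(C)CC=P(c1ccccc1)(c1ccccc1)c1ccccc1 | intermediate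
7 | (4aS,8aS)-5,5,8a-trimethyl-3,4,4a,5,8,8a-hexahydronaphthalen-1(2H)-one | O=C1CCC[C@H]2C(C)(C)C=CC[C@]12C | intermediate
8 | (4aS,8aS)-5,5,8a-trimethyloctahydronaphthalen-1(2H)-one | O=C1CCC[C@H]2C(C)(C)CCC[C@]12C | intermediate
9 | potassium (4aS,8aS)-5,5,8a-trimethyl-3,4,4a,5,6,7,8,8a-octahydronaphthalen-1-olate (not isolated) | [K+].[O-]C1=CCC[C@H]2C(C)(C)CCC[C@]12C | intermediate
10 | (4aS,8aS)-5,5,8a-trimethyl-3,4,4a,5,6,7,8,8a-octahydronaphthalen-1-yl trifluoromethanesulfonate | O=S(=O)(OC1=CCC[C@H]2C(C)(C)CCC[C@]12C)C(F)(F)F | intermediate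
11 | (3R)-5-methoxy-3-methyl-5-oxopentanoic acid (methyl hydrogen (R)-3-methylglutarate) | OC(=O)C[C@@H](C)CC(=O)OC | starting material
12 | methyl (3R)-5-hydroxy-3-methylpentanoate | OCC[C@@H](C)CC(=O)OC | intermediate
13 | methyl (3R)-5-{[tert-butyl(dimethyl)silyl]oxy}-3-methylpentanoate | CC(C)(C)[Si](C)(C)OCC[C@@H](C)CC(=O)OC | intermediate
14 | (3S)-5-{[tert-butyl(dimethyl)silyl]oxy}-3-methylpentan-1-ol | CC(C)(C)[Si](C)(C)OCC[C@@H](C)CCO | intermediate
15 | tert-butyl{[(3R)-5-iodo-3-methylpentyl]oxy}dimethylsilane | CC(C)(C)[Si](C)(C)OCC[C@@H](C)CCI | intermediate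
16 | [(3R)-5-{[tert-butyl(dimethyl)silyl]oxy}-3-methylpentyl](iodo)zinc (not isolated) | CC(C)(C)[Si](C)(C)OCC[C@@H](C)CC[Zn]I | intermediate
17 | tert-butyldimethyl{[(3S)-3-methyl-5-[(4aS,8aS)-5,5,8a-trimethyl-3,4,4a,5,6,7,8,8a-octahydronaphthalen-1-yl]pentyl]oxy}silane | CC(C)(C)[Si](C)(C)OCC[C@@H](C)CCC1=CCC[C@H]2C(C)(C)CCC[C@]12C | intermediate
18 | C8 alkylborane: 17 with hydrogen added to C9 and BH2 to C8, both on the α face, trans to the C10 methyl group (not isolated) | CC(C)(C)[Si](C)(C)OCC[C@@H](C)CC[C@H]1[C@H](B)CC[C@H]2C(C)(C)CCC[C@]12C | intermediate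
19 | (1R,2R,4aS,8aS)-1-[(3S)-5-{[tert-butyl(dimethyl)silyl]oxy}-3-methylpentyl]-5,5,8a-trimethyldecahydronaphthalen-2-ol | CC(C)(C)[Si](C)(C)OCC[C@@H](C)CC[C@H]1[C@H](O)CC[C@H]2C(C)(C)CCC[C@]12C | intermediate
20 | (1R,4aS,8aS)-1-[(3S)-5-{[tert-butyl(dimethyl)silyl]oxy}-3-methylpentyl]-5,5,8a-trimethyloctahydronaphthalen-2(1H)-one | CC(C)(C)[Si](C)(C)OCC[C@@H](C)CC[C@H]1C(=O)CC[C@H]2C(C)(C)CCC[C@]12C | intermediate
21 | potassium (1R,4aS,8aS)-1-[(3S)-5-{[tert-butyl(dimethyl)silyl]oxy}-3-methylpentyl]-5,5,8a-trimethyl-1,4,4a,5,6,7,8,8a-octahydronaphthalen-2-olate (not isolated) | CC(C)(C)[Si](C)(C)OCC[C@@H](C)CC[C@H]1C([O-])=CC[C@H]2C(C)(C)CCC[C@]12C.[K+] | intermediate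
22 | (1R,4aS,8aS)-1-[(3S)-5-{[tert-butyl(dimethyl)silyl]oxy}-3-methylpentyl]-5,5,8a-trimethyl-1,4,4a,5,6,7,8,8a-octahydronaphthalen-2-yl trifluoromethanesulfonate | CC(C)(C)[Si](C)(C)OCC[C@@H](C)CC[C@H]1C(OS(=O)(=O)C(F)(F)F)=CC[C@H]2C(C)(C)CCC[C@]12C | intermediate
23 | (1R,4aS,8aS)-1-[(3S)-5-hydroxy-3-methylpentyl]-5,5,8a-trimethyl-1,4,4a,5,6,7,8,8a-octahydronaphthalen-2-yl trifluoromethanesulfonate (not isolated) | OCC[C@@H](C)CC[C@H]1C(OS(=O)(=O)C(F)(F)F)=CC[C@H]2C(C)(C)CCC[C@]12C | intermediate
24 | (3S)-3-methyl-5-[(1R,4aS,8aS)-5,5,8a-trimethyl-2-{[(trifluoromethyl)sulfonyl]oxy}-1,4,4a,5,6,7,8,8a-octahydronaphthalen-1-yl]pentyl acetate | CC(=O)OCC[C@@H](C)CC[C@H]1C(OS(=O)(=O)C(F)(F)F)=CC[C@H]2C(C)(C)CCC[C@]12C | intermediate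
25 | (1R,4aS,8aS)-1-[(3S)-5-(acetyloxy)-3-methylpentyl]-5,5,8a-trimethyl-1,4,4a,5,6,7,8,8a-octahydronaphthalene-2-carboxylic acid | CC(=O)OCC[C@@H](C)CC[C@H]1C(C(=O)O)=CC[C@H]2C(C)(C)CCC[C@]12C | target

**Step count and risks**
Total step count: 14. Longest linear sequence: 10 steps (steps 1–4 and 9–14; the side-chain branch, steps 5–8 and 9–14, is equally long).

Steps most likely to fail:

1. Step 1 (Proposed new method). Face discrimination on the α-methyl enone may be poor, or the weakly nucleophilic aldehyde enol silane may add too slowly. The fallback sets out from 1 and takes C5 from a stereospecific rearrangement.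
   - Corey–Bakshi–Shibata reduction of 1 ((R)-2-methyl-CBS-oxazaborolidine, BH3·SMe2) should give (1S)-2-methylcyclohex-2-en-1-ol F1.
   - Acylation with 2-methylpropanoyl chloride (pyridine, DMAP) gives (1S)-2-methylcyclohex-2-en-1-yl 2-methylpropanoate F2.
   - LiN(iPr)2 and Me3SiCl (THF, −78 °C) give trimethyl[(2-methyl-1-{[(1S)-2-methylcyclohex-2-en-1-yl]oxy}prop-1-en-1-yl)oxy]silane F3. On warming this should undergo suprafacial Ireland–Claisen rearrangement to trimethylsilyl 2-methyl-2-[(1R)-2-methylcyclohex-2-en-1-yl]propanoate F4, hydrolysed on work-up to 2-methyl-2-[(1R)-2-methylcyclohex-2-en-1-yl]propanoic acid F5.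
   - Excess BH3·THF followed by NaOH/H2O2 reduces the acid and hydroborates the alkene anti to the C5 substituent, giving (1R,2R,3R)-3-(1-hydroxy-2-methylpropan-2-yl)-2-methylcyclohexan-1-ol F6.
   - Swern oxidation gives 2-methyl-2-[(1R,2R)-2-methyl-3-oxocyclohexyl]propanal F7.
   - Me3SiCl, NaI and Et3N in MeCN (equilibrating conditions, more substituted enol silane) return to the route at 3.

2. Step 2. The congested enolate may react at oxygen, or add to the aldehyde of a second molecule, faster than it alkylates at C10, and the ylide may then fail to close. The fallback sets out from 3 and removes the aldehyde before any enolate is formed. Wittig methylenation of 3 with Ph3P=CH2 (THF, −78 to 0 °C) should give trimethyl{[(3S)-2-methyl-3-(2-methylbut-3-en-2-yl)cyclohex-1-en-1-yl]oxy}silane F8. MeLi (THF, 0 °C) then frees lithium (3S)-2-methyl-3-(2-methylbut-3-en-2-yl)cyclohex-1-en-1-olate F9, which allyl bromide should alkylate at C10 trans to the C5 substituent to give (2S,3S)-2-methyl-3-(2-methylbut-3-en-2-yl)-2-(prop-2-en-1-yl)cyclohexan-1-one F10. Ring-closing metathesis with the second-generation Grubbs catalyst RuCl2(=CHPh)(PCy3)(H2IMes) (CH2Cl2, 40 °C) closes ring A and returns to the route at 7.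

3. Step 9. Oxidative addition and transmetalation at the triflate next to the quaternary C10 may be slow, so that protodemetalation of the zinc reagent or reduction of the triflate takes over. The fallback sets out from 8 and reverses the polarity. Condensation with 2,4,6-tri(propan-2-yl)benzenesulfonohydrazide (cat. HCl, MeOH) gives N'-[(4aS,8aS)-5,5,8a-trimethyloctahydronaphthalen-1(2H)-ylidene]-2,4,6-tri(propan-2-yl)benzenesulfonohydrazide F11. Shapiro reaction (n-BuLi, 2.2 equiv, THF–TMEDA, −78 to 0 °C) gives [(4aS,8aS)-5,5,8a-trimethyl-3,4,4a,5,6,7,8,8a-octahydronaphthalen-1-yl]lithium F12, which is alkylated with iodide 15 and returns to the route at 17.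

**Further compounds**
F1 | step 1 | (1S)-2-methylcyclohex-2-en-1-ol | O[C@H]1CCCC=C1C
F2 | step 1 | (1S)-2-methylcyclohex-2-en-1-yl 2-methylpropanoate | CC(C)C(=O)O[C@H]1CCCC=C1C
F3 | step 1 | trimethyl[(2-methyl-1-{[(1S)-2-methylcyclohex-2-en-1-yl]oxy}prop-1-en-1-yl)oxy]silane | CC(C)=C(O[Si](C)(C)C)O[C@H]1CCCC=C1C
F4 | step 1 | trimethylsilyl 2-methyl-2-[(1R)-2-methylcyclohex-2-en-1-yl]propanoate | CC1=CCCC[C@H]1C(C)(C)C(=O)O[Si](C)(C)C
F5 | step 1 | 2-methyl-2-[(1R)-2-methylcyclohex-2-en-1-yl]propanoic acid | CC1=CCCC[C@H]1C(C)(C)C(=O)O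
F6 | step 1 | (1R,2R,3R)-3-(1-hydroxy-2-methylpropan-2-yl)-2-methylcyclohexan-1-ol | O[C@@H]1CCC[C@@H](C(C)(C)CO)[C@H]1C
F7 | step 1 | 2-methyl-2-[(1R,2R)-2-methyl-3-oxocyclohexyl]propanal | O=C1CCC[C@@H](C(C)(C)C=O)[C@H]1C
F8 | step 2 | trimethyl{[(3S)-2-methyl-3-(2-methylbut-3-en-2-yl)cyclohex-1-en-1-yl]oxy}silane | C[Si](C)(C)OC1=C(C)[C@H](C(C)(C)C=C)CCC1
F9 | step 2 | lithium (3S)-2-methyl-3-(2-methylbut-3-en-2-yl)cyclohex-1-en-1-olate | [Li]OC1=C(C)[C@H](C(C)(C)C=C)CCC1
F10 | step 2 | (2S,3S)-2-methyl-3-(2-methylbut-3-en-2-yl)-2-(prop-2-en-1-yl)cyclohexan-1-one | O=C1CCC[C@@H](C(C)(C)C=C)[C@]1(C)CC=C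
F11 | step 9 | N'-[(4aS,8aS)-5,5,8a-trimethyloctahydronaphthalen-1(2H)-ylidene]-2,4,6-tri(propan-2-yl)benzenesulfonohydrazide | CC(C)c1cc(C(C)C)c(S(=O)(=O)NN=C2CCC[C@H]3C(C)(C)CCC[C@]23C)c(C(C)C)c1
F12 | step 9 | [(4aS,8aS)-5,5,8a-trimethyl-3,4,4a,5,6,7,8,8a-octahydronaphthalen-1-yl]lithium | [Li]C1=CCC[C@H]2C(C)(C)CCC[C@]12C
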